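Temperature and time act on this pair of flasks through one clock: north-east and south-west carry the substrate and reagent charges of Wednesday's run, so each can be read as Wednesday's run at an equivalent time.

common to all: left-handed substrate 26 mM; right-handed substrate 26 mM; reagent 104 mM; added ligand 0.13 mM
- Wednesday's: racemization catalyst 26 µM; temperature 20 °C; run made earlier
- Saturday's: racemization catalyst 39 µM; temperature 31 °C; run made earlier
- north-east: racemization catalyst 52 µM; temperature 35 °C; time 50 min
- south-west: racemization catalyst 52 µM; temperature 15 °C; time 50 min

- Wednesday's (time / min: left-handed product / %, right-handed product / %): 15.0: 20, 12; 30.0: 34, 16; 50.0: 45, 24; 60.0: 45, 29
- Saturday's (time / min: left-handed product / %, right-handed product / %): 8.00: 29, 12; 15.0: 36, 22; 25.0: 43, 30; 30.0: 50, 31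

(each reading ± 2 percentage points)

* the flask with the highest excess of left-handed product over right-handed product ("all alike" if they lie within 1.5 percentage points) (north-east / south-west / all alike)
* excess of left-handed product over right-handed product at the end, north-east
* excess of left-handed product over right-handed product at the end, south-west

- reagent is single-handed; left-handed substrate and right-handed substrate are mirror images of each other, charged as a racemate, each of them at the stated concentration
- the earlier runs were read with a standard deviation of 2 percentage points
- an excess is the difference of the two amounts in percent of their sum
- an excess is below zero if the other one leads
- the handed part of reagent does not stay in what it makes, so the products of the two hands are mirror images too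

The clock comes from the loss of right-handed substrate, 0.0129 /min in Wednesday's run and 0.0387 /min in Saturday's, which gives an activation energy of 74.2 kJ/mol. Were Wednesday's right-handed reading one standard deviation higher, south-west's equivalent time would be 31.6 min; as read it is 29.5 min, close to Wednesday's reading at 30.0 min. So south-west's excess is about 36.0 %. The right-handed reading weighs heavier: one standard deviation higher, it brings that excess to 30.8 %, against 33.3 % for the left-handed reading one standard deviation lower.

The same pair of readings gives the selectivity factor, the ratio of the logarithms of the shares of each hand left, 2.95. The share of left-handed substrate left is the share of right-handed substrate left, raised to this power. Wednesday's last right-handed reading then gives 46.1 % left-handed product against 45 % read, within the scatter, so these readings ask for no racemization term.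

North-east stands at 220 min on the clock, past Wednesday's last reading. A first round at Wednesday's mean reagent, 87.5 %, leaves 5.91 % of the right-handed substrate and 51.5 % of the reagent. Putting the mean of that and the charge back in leaves 8.64 %, an excess of 4.48 %.

The forecast names south-west, with 10 % for north-east and 35 % for south-west, since “the excess falls as conversion rises”; for north-east it stands above this reckoning.

The simulation gives 9.17 % in north-east and 37.7 % in south-west, so south-west leads.

    racemization catalyst + added ligand ⇌ idle complex, settled at all times (K = 11000 /M, ΔH = −6.00 kJ/mol)
    reagent + right-handed substrate → right-handed product (k = 0.690 /M/min, Ea = 75.0 kJ/mol)
    left-handed substrate + racemization catalyst ⇌ right-handed substrate + racemization catalyst, rate k3*[racemization catalyst]*[left-handed substrate] forward; the back reaction follows from the equilibrium constant (k = 180 /M/min, Ea = 41.0 kJ/mol)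
    2 racemization catalyst → spent catalyst (k = 270 /M/min, Ea = 60.0 kJ/mol)
    reagent + left-handed substrate → left-handed product (k = 2.00 /M/min, Ea = 72.0 kJ/mol)
    (constants at 35 °C)

South-west's 16.3 % right-handed product at the end gives, through 2.95, 34.4 % left-handed product; 35.9 % stands there. North-east ends above the reckoned 4.48 %. South-west's excess stands high mainly because of the hour of its reading: left ten times as long, south-west gives 11.9 % instead of 37.7 %. The south-west flask run at 30 °C ends with 37.6 % right-handed product, which through 2.95 means 49.2 % left-handed product and an excess of 13.4 %; the simulation gives 51.0 % and 15.1 %.

The earlier runs and the new flask come from a simulation for substances that don't exist, and the scatter is random.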